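## The problem

The target (9) is a 3-methoxyflavone: ring A is fused to the pyranone ring C through C4a–C8a, ring B sits on C2, and oxygen is attached to C3, C6, C7, C2', C4' and C5'. It has no stereocentre, so the whole difficulty lies in telling six oxygens apart: four are methyl ethers, while those at C6 and C5' must end as free phenols. A conventional flavonoid route would carry these two phenols as benzyl ethers from the start, which costs two non-commercial building blocks made by selective protection and a deprotection at the end. The skeleton raises the usual questions: the C2–C1' bond is flanked by the 2'-methoxy group, and ring C must close as a six-membered pyranone with oxygen on C3, not as a five-membered aurone. The sensitive points are the pyranone, which hydroxide or alkoxide opens at C2 on heating, and the 5'-hydroxy-2',4'-dimethoxyphenyl ring, a para-alkoxyphenol that strong oxidants take to a quinone. The enabling feature is positional: C6 is ortho to the C7 methoxy group and para to the ring oxygen O1, and C5' is ortho to the C4' methoxy group and para to the C2' methoxy group. These are the carbons at which a resorcinol-derived ring A ketone and a 2,4-dioxygenated ring B aldehyde take up bromine, so a C–Br bond can stand in for each free C–OH through the whole assembly and be converted into it at the end.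

## Retrosynthesis

**From 9 to 7.** The first cut is at the C6–O and C5'–O bonds, which become the two C–Br bonds of 6,5'-dibromo-3,7,2',4'-tetramethoxyflavone (7). In the forward sense both bromides are borylated to the bis(boronate) 8, which is oxidised in the same flask. The neighbouring cut, at O–benzyl bonds, would push two protected phenols back through every earlier step and into both building blocks. Compound 7 has the same skeleton as 9, but none of its oxygens needs to be distinguished from another: each is the carbonyl, the ring oxygen or a methyl ether. The forward reaction must borylate two electron-rich, ortho-methoxylated aryl bromides in one molecule and oxidise the boronates without opening the pyranone or over-oxidising ring B.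

**From 7 to 6.** The O–CH3 bond at C3 is cut, giving the flavonol 6. Putting this methyl group on late, instead of carrying a methoxy group on the ketone side chain, lets ring C be made by the mildest flavonol-forming reaction. Compound 6 has a single acidic hydroxyl, so the methylation needs no selectivity.

**From 6 to 4.** Ring C is opened at O1–C2 and the C3–O bond is removed, giving the 2'-hydroxychalcone 4; the forward reaction passes through the dihydroflavonol 5. The alternative of acylating the ketone with a ring B acid derivative and cyclodehydrating the diketone would give a C3-unsubstituted flavone and require a separate C3 oxidation. The chosen closure delivers ring C and the C3 oxygen in one operation with aqueous base and H2O2 near room temperature, where aryl bromides are spectators. The closure must be 6-endo; the hydrogen at C5 (no substituent ortho to the carbonyl on ring A) favours the flavonol over the aurone.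

**From 4 to 2 and 3.** The Cα=Cβ bond of the enone is cut to the bromoacetophenone 2 and the bromoaldehyde 3, dividing the molecule into a ring A piece and a ring B piece of similar size. The condensation has only one course because 3 cannot enolise.

**From 2 to 1.** The C5–Br bond of 2 is cut to paeonol (1), a commodity natural product. The bromination must go para to the hydroxyl and not to C3 or the acetyl methyl group. Aldehyde 3 is bought with its bromine already in place.

## Roads not taken

**Alternative 1:** Ring C is cut at three bonds, C4a–C4, C4–C3 and O1–C2. The flavone then arises from 4-(benzyloxy)-2-iodo-5-methoxyphenol (A2), carbon monoxide and 1-(benzyloxy)-5-ethynyl-2,4-dimethoxybenzene (A3).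
- Forward key step: PdCl2(PPh3)2 under CO in diethylamine; zerovalent palladium inserts into the C–I bond of A2, CO inserts, the acyl group couples with A3, and the amine mediates 6-endo closure to 6,5'-bis(benzyloxy)-7,2',4'-trimethoxyflavone (A1).
- Merits: three bonds and ring C in one step, high convergence, and no oxidative chalcone cyclisation, whose behaviour with an ortho-substituted ring B is harder to predict.
- Weak points: A1 has hydrogen at C3, so the 3-methoxy group needs a C3 oxidation and a methylation after the key step. Both phenols travel as benzyl ethers, so A2 and A3 each need a multistep preparation with a selective protection, and a hydrogenolysis is added at the end. The 5-exo closure to an aurone competes.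
- Comparison: in convergence and bonds formed per step this road is better. The chosen plan sets against it building blocks that are bought or one step from a commodity, a C3 oxygen delivered during ring closure, no protecting group, and about half the number of operations.

**Alternative 2:** The cut is at the two bonds joining ring A to ring C, C8a–O1 and C4a–C4. Ring A comes from an aryne generated from 3-(benzyloxy)-2-chloro-4-methoxy-6-(trimethylsilyl)phenyl trifluoromethanesulfonate (A5), and the rest from (Z)-3-[5-(benzyloxy)-2,4-dimethoxyphenyl]-2-methoxyprop-2-enoic acid (A6).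
- Forward key step: CsF releases the 3-chloroaryne from A5. The carboxylate oxygen of A6 adds at the aryne carbon remote from chlorine (the future C8a). The aryl anion next to chlorine (the future C4a) takes the acyl group from oxygen, a formal insertion into the acid C–O bond, giving the hydroxyaryl enone A4.
- Merits: a skeletal C–C bond is formed, the 3-methoxy group is carried in from the acid, and the chlorine gives dependable aryne regiocontrol through its inductive effect.
- Weak points: A4 is still acyclic, so ring C needs a separate oxidative closure. The chlorine at C5 has no counterpart in the target and must be removed reductively without saturating C2=C3. A5 is a pentasubstituted benzene that needs a long preparation. Two benzyl ethers again require removal.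
- Comparison: this road is more constructive at the key step and avoids a double palladium reaction on electron-rich bromides. The chosen plan sets against it that its halogens are converted into required oxygens rather than discarded, that ring C closes with its C3 oxygen in one step, and that the route is much shorter.

**Alternative 3:** Ring B is cut at three bonds, C5'–C6', C1'–C2' and C2'–C3'. It is then built on 6-(benzyloxy)-2-ethynyl-3,7-dimethoxy-4H-chromen-4-one (A8) with the zerovalent chromium carbene complex (CO)5Cr=C(OBn)C(OMe)=CH2 (A9).
- Forward key step: heating in a Dötz benzannulation; loss of one CO, alkyne insertion, CO insertion, six-electron ring closure and tautomerisation give 6,5'-bis(benzyloxy)-2'-hydroxy-3,7,4'-trimethoxyflavone (A7).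
- Merits: this is the only road whose key step closes a ring. The intrinsic regiochemistry fits ring B: the new phenol at C2' is para to the carbene-derived benzyloxy group at C5', and the chromone ends up ortho to the phenol. The three ring B oxygens emerge already differentiated.
- Weak points: chromium is stoichiometric. A9 is an unusual O-benzyl α-alkoxyvinyl carbene. The alkyne of A8 is conjugated to the pyranone and electron-poor, a class that benzannulates less reliably. A8 itself needs a long synthesis of a 6-benzyloxy-3-methoxychromone followed by C2 alkynylation. The para-alkoxyphenol of A7 is exposed to the oxidant that removes chromium. Methylation of the 2'-hydroxyl and hydrogenolysis still follow.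
- Comparison: as ring construction it is the most ambitious, forming three C–C bonds where the chosen key step forms two C–O bonds. The chosen plan sets against it catalytic palladium instead of stoichiometric chromium, commercial inputs, and five steps in all.

Key step: step 5

Remark: the dihydroflavonol 5 forms as a trans racemate and both of its stereocentres become sp2 in the same step, so no stereocontrol is needed anywhere in the route.

## Route

Step 1
Reactants: 1 paeonol (1-(2-hydroxy-4-methoxyphenyl)ethanone)
Product: 2 1-(5-bromo-2-hydroxy-4-methoxyphenyl)ethanone
Conditions: NBS (1.05 equiv), MeCN, 0 °C to rt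
Reagents that add atoms: N-bromosuccinimide, O=C1CCC(=O)N1Br
Why: Electrophilic aromatic bromination; C5 is para to the free hydroxyl and ortho to the methoxy group, whereas C3 is flanked by two substituents, and neutral NBS without acid or radical initiation leaves the hydrogen-bonded acetyl group unenolised.

Step 2
Reactants: 2 1-(5-bromo-2-hydroxy-4-methoxyphenyl)ethanone; 3 5-bromo-2,4-dimethoxybenzaldehyde
Product: 4 (E)-1-(5-bromo-2-hydroxy-4-methoxyphenyl)-3-(5-bromo-2,4-dimethoxyphenyl)prop-2-en-1-one
Conditions: KOH (50% aq), EtOH, rt; then 1 M HCl
Reagents that add atoms: none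
Why: Claisen–Schmidt condensation; the ketone enolate adds to the non-enolisable aldehyde and the aldol dehydrates by E1cB to the conjugated enone in the thermodynamically favoured E geometry, while both aryl bromides are inert to aqueous hydroxide at room temperature.

Step 3
Reactants: 4 (E)-1-(5-bromo-2-hydroxy-4-methoxyphenyl)-3-(5-bromo-2,4-dimethoxyphenyl)prop-2-en-1-one
Product: 6 6-bromo-2-(5-bromo-2,4-dimethoxyphenyl)-3-hydroxy-7-methoxy-4H-chromen-4-one, via trans-dihydroflavonol 5 (not isolated)
Conditions: H2O2 (30% aq), NaOH (aq), MeOH/THF, 0 °C to rt; then 1 M HCl
Reagents that add atoms: hydrogen peroxide, OO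
Why: Algar–Flynn–Oyamada reaction; the phenoxide closes 6-endo onto the β-carbon while hydroperoxide delivers oxygen to C3, giving the racemic trans-dihydroflavonol 5, which excess alkaline peroxide dehydrogenates to the flavonol so that both transient stereocentres disappear. The hydrogen at C5 (no substituent ortho to the carbonyl on ring A) favours the flavonol over the aurone.

Step 4
Reactants: 6 6-bromo-2-(5-bromo-2,4-dimethoxyphenyl)-3-hydroxy-7-methoxy-4H-chromen-4-one
Product: 7 6-bromo-2-(5-bromo-2,4-dimethoxyphenyl)-3,7-dimethoxy-4H-chromen-4-one (6,5'-dibromo-3,7,2',4'-tetramethoxyflavone)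
Conditions: MeI, K2CO3, acetone, reflux
Reagents that add atoms: iodomethane, CI
Why: Williamson ether synthesis; the 3-hydroxyl is the only acidic proton in 6, its potassium salt is methylated by SN2 attack on MeI, and carbonate in acetone touches neither the pyranone nor the aryl bromides.

Step 5
Reactants: 7 6-bromo-2-(5-bromo-2,4-dimethoxyphenyl)-3,7-dimethoxy-4H-chromen-4-one
Product: 9 6,5'-dihydroxy-3,7,2',4'-tetramethoxyflavone, via bis(pinacolboronate) 8 (not isolated)
Conditions: Pd(dppf)Cl2·CH2Cl2 (10 mol %), B2pin2 (3 equiv), KOAc (6 equiv), 1,4-dioxane, 90 °C; then NaBO3·4H2O, THF/H2O, 0 °C to rt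
Reagents that add atoms: bis(pinacolato)diboron, CC1(C)OB(OC1(C)C)B1OC(C)(C)C(C)(C)O1 (boryl groups of 8); sodium perborate NaBO3, [Na+].[O-]OB=O (oxygen atoms at C6 and C5' of 9)
Why: Pd(dppf)Cl2 is reduced in the flask to zerovalent palladium, which inserts into each C–Br bond to give Ar–Pd(dppf)–Br (divalent palladium); bromide–acetate exchange gives Ar–Pd(dppf)–OAc, whose Pd–O bond drives transmetalation with B2pin2, and reductive elimination releases the aryl pinacolboronate and returns zerovalent palladium, two such cycles giving 8. In the second stage the peroxoborate anion adds to each boron, the aryl group migrates from boron to oxygen with loss of borate, and hydrolysis of the aryl borate frees the phenol, so the C6–O and C5'–O bonds form exactly where the bromines stood. The closest known reaction type is Miyaura borylation of aryl bromides followed by oxidation of the arylboronates to phenols in one pot. No ring is closed and no stereocentre is created. The step needs chemoselectivity only, since the positions are fixed by the bromines: KOAc is too weak a base to promote Suzuki coupling of 8 with unreacted bromide or to open the pyranone, and perborate at room temperature oxidises C–B bonds but not the C2=C3 enol ether or, in measured excess, the para-alkoxyphenol of ring B. Each C–Br bond has only one ortho substituent, a methoxy group, so oxidative addition is slowed but not blocked.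

## Compound list

1 | paeonol, 1-(2-hydroxy-4-methoxyphenyl)ethanone | CC(=O)c1ccc(OC)cc1O | starting material
2 | 1-(5-bromo-2-hydroxy-4-methoxyphenyl)ethanone | CC(=O)c1cc(Br)c(OC)cc1O | intermediate
3 | 5-bromo-2,4-dimethoxybenzaldehyde | COc1cc(OC)c(C=O)cc1Br | starting material
4 | (E)-1-(5-bromo-2-hydroxy-4-methoxyphenyl)-3-(5-bromo-2,4-dimethoxyphenyl)prop-2-en-1-one | COc1cc(O)c(C(=O)/C=C/c2cc(Br)c(OC)cc2OC)cc1Br | intermediate
5 | rac-(2R,3R)-6-bromo-2-(5-bromo-2,4-dimethoxyphenyl)-3-hydroxy-7-methoxychroman-4-one (trans-dihydroflavonol, racemic, one enantiomer drawn) | COc1cc(OC)c(cc1Br)[C@@H]2[C@H](C(=O)c3cc(Br)c(OC)cc3O2)O | intermediate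
6 | 6-bromo-2-(5-bromo-2,4-dimethoxyphenyl)-3-hydroxy-7-methoxy-4H-chromen-4-one | COc1cc(OC)c(-c2oc3cc(OC)c(Br)cc3c(=O)c2O)cc1Br | intermediate
7 | 6-bromo-2-(5-bromo-2,4-dimethoxyphenyl)-3,7-dimethoxy-4H-chromen-4-one (6,5'-dibromo-3,7,2',4'-tetramethoxyflavone) | COc1cc(OC)c(-c2oc3cc(OC)c(Br)cc3c(=O)c2OC)cc1Br | intermediate
8 | 6,5'-bis(4,4,5,5-tetramethyl-1,3,2-dioxaborolan-2-yl)-3,7,2',4'-tetramethoxyflavone | COc1cc(OC)c(-c2oc3cc(OC)c(B4OC(C)(C)C(C)(C)O4)cc3c(=O)c2OC)cc1B1OC(C)(C)C(C)(C)O1 | intermediate
9 | 6,5'-dihydroxy-3,7,2',4'-tetramethoxyflavone | COc1cc(OC)c(-c2oc3cc(OC)c(O)cc3c(=O)c2OC)cc1O | target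

## Step count and risks

Total step count: 5. Longest linear sequence: 5 steps (1 → 2 → 4 → 6 → 7 → 9); aldehyde 3 enters at step 2.

**Step 5 (key step).**
- What may go wrong: incomplete borylation or hydrodebromination at the more electron-rich C5'–Br bond, so that one position ends as C–H or remains C–Br. Cross-coupling between a boronate already formed and bromide still present is a second risk. In the oxidation stage, excess diboron can consume oxidant, and the para-alkoxyphenol of ring B can be over-oxidised if the perborate charge is too large.
- Fallback, from 7 back to 9: form the C–O bonds directly by palladium-catalysed etherification with benzyl alcohol ([Pd(allyl)Cl]2, RockPhos, Cs2CO3, toluene, 90 °C). This should give 6,5'-bis(benzyloxy)-3,7,2',4'-tetramethoxyflavone F1, and hydrogenolysis (H2, Pd/C, EtOAc/MeOH, rt) should release both phenols to give 9.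

**Step 3.**
- What may go wrong: the ortho-methoxy group twists ring B out of conjugation, which can stall the sequence at the dihydroflavonol stage or divert the closure through the α-carbon to aurone-type material. The dibromochalcone may also dissolve poorly in aqueous methanol.
- Fallback, from 4 back to 6: oxidative cyclisation of 4 with catalytic I2 in DMSO at 120 °C should give 6-bromo-2-(5-bromo-2,4-dimethoxyphenyl)-7-methoxy-4H-chromen-4-one F2. Epoxidation of its C2=C3 bond with dimethyldioxirane in acetone/CH2Cl2 should give the racemic cis-fused epoxide 6-bromo-2-(5-bromo-2,4-dimethoxyphenyl)-2,3-epoxy-7-methoxychroman-4-one F3. A trace of p-TsOH should open this and let it tautomerise to the flavonol 6.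

**Step 2.**
- What may go wrong: the condensation may stop at partial conversion, because the phenoxide of 2 lowers the acidity of the acetyl group and the ortho-substituted, electron-rich aldehyde is a poor electrophile. The chalcone may also partly close to the flavanone during acidic work-up.
- Fallback, from 2 back to 4: mask the phenol with MOMCl and i-Pr2NEt in CH2Cl2 to give 1-[5-bromo-4-methoxy-2-(methoxymethoxy)phenyl]ethanone F4. Condensation with 3 (KOH, EtOH, rt) should then give (E)-1-[5-bromo-4-methoxy-2-(methoxymethoxy)phenyl]-3-(5-bromo-2,4-dimethoxyphenyl)prop-2-en-1-one F5, and brief HCl in MeOH should remove the acetal to return chalcone 4.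

## Further compounds

F1 | step 5 | 6,5'-bis(benzyloxy)-3,7,2',4'-tetramethoxyflavone | COc1cc(OC)c(-c2oc3cc(OC)c(OCc4ccccc4)cc3c(=O)c2OC)cc1OCc1ccccc1
F2 | step 3 | 6-bromo-2-(5-bromo-2,4-dimethoxyphenyl)-7-methoxy-4H-chromen-4-one | COc1cc(OC)c(-c2cc(=O)c3cc(Br)c(OC)cc3o2)cc1Br
F3 | step 3 | 6-bromo-2-(5-bromo-2,4-dimethoxyphenyl)-2,3-epoxy-7-methoxychroman-4-one (cis-fused oxirane, racemic, one enantiomer drawn) | COc1cc(OC)c(cc1Br)[C@]12O[C@H]1C(=O)c1cc(Br)c(OC)cc1O2
F4 | step 2 | 1-[5-bromo-4-methoxy-2-(methoxymethoxy)phenyl]ethanone | COCOc1cc(OC)c(Br)cc1C(C)=O
F5 | step 2 | (E)-1-[5-bromo-4-methoxy-2-(methoxymethoxy)phenyl]-3-(5-bromo-2,4-dimethoxyphenyl)prop-2-en-1-one | COCOc1cc(OC)c(Br)cc1C(=O)/C=C/c1cc(Br)c(OC)cc1OC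
A1 | alternative 1 | 6,5'-bis(benzyloxy)-7,2',4'-trimethoxyflavone | COc1cc(OC)c(-c2cc(=O)c3cc(OCc4ccccc4)c(OC)cc3o2)cc1OCc1ccccc1
A2 | alternative 1 | 4-(benzyloxy)-2-iodo-5-methoxyphenol | COc1cc(O)c(I)cc1OCc1ccccc1
A3 | alternative 1 | 1-(benzyloxy)-5-ethynyl-2,4-dimethoxybenzene | C#Cc1cc(OCc2ccccc2)c(OC)cc1OC
A4 | alternative 2 | (Z)-1-[3-(benzyloxy)-2-chloro-6-hydroxy-4-methoxyphenyl]-3-[5-(benzyloxy)-2,4-dimethoxyphenyl]-2-methoxyprop-2-en-1-one | CO/C(C(=O)c1c(O)cc(OC)c(OCc2ccccc2)c1Cl)=C\c1cc(OCc2ccccc2)c(OC)cc1OC
A5 | alternative 2 | 3-(benzyloxy)-2-chloro-4-methoxy-6-(trimethylsilyl)phenyl trifluoromethanesulfonate | COc1cc([Si](C)(C)C)c(OS(=O)(=O)C(F)(F)F)c(Cl)c1OCc1ccccc1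
A6 | alternative 2 | (Z)-3-[5-(benzyloxy)-2,4-dimethoxyphenyl]-2-methoxyprop-2-enoic acid | CO/C(C(=O)O)=C\c1cc(OCc2ccccc2)c(OC)cc1OC
A7 | alternative 3 | 6,5'-bis(benzyloxy)-2'-hydroxy-3,7,4'-trimethoxyflavone | COc1cc(O)c(-c2oc3cc(OC)c(OCc4ccccc4)cc3c(=O)c2OC)cc1OCc1ccccc1
A8 | alternative 3 | 6-(benzyloxy)-2-ethynyl-3,7-dimethoxy-4H-chromen-4-one | C#Cc1oc2cc(OC)c(OCc3ccccc3)cc2c(=O)c1OC
A9 | alternative 3 | pentacarbonyl[benzyloxy(1-methoxyvinyl)carbene]chromium, (CO)5Cr=C(OBn)C(OMe)=CH2 | C=C(OC)C(OCc1ccccc1)=[Cr](=C=O)(=C=O)(=C=O)(=C=O)=C=O
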